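Enzyme and rate do not keep step.

| flask | starting material | enzyme | impurity | remark |
|---|---|---|---|---|
| north-west | 0.20 M | 10 µM | 5.6 µM | run made earlier |
| west | 0.20 M | 15 µM | 5.6 µM | run made earlier |
| flask | 0.20 M | 20 µM | 5.6 µM |  |

| run | time / h | product / % | starting material / % |
|---|---|---|---|
| north-west | 0.133 | 3.2 | 98.1 |
| north-west | 0.333 | 4.8 | 95.4 |
| north-west | 0.667 | 9.7 | 90.7 |
| north-west | 1.00 | 13.4 | 85.1 |
| north-west | 1.33 | 18.0 | 81.2 |
| north-west | 2.00 | 27.1 | 72.4 |
| north-west | 2.50 | 33.8 | 66.1 |
| west | 0.133 | 4.2 | 95.1 |
| west | 0.333 | 9.7 | 89.4 |
| west | 0.667 | 19.8 | 79.6 |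
| west | 1.00 | 30.3 | 71.3 |
| west | 1.33 | 38.2 | 61.5 |
| west | 2.00 | 54.5 | 44.9 |
| west | 2.50 | 66.7 | 33.7 |

(standard deviation of a reading: 0.5 percentage points)

* apparent order in enzyme when 50% of the starting material are converted (percent change of the rate of making product for one percent more enzyme charged)
* factor on the rate of making product when 50% of the starting material are converted if enzyme is charged twice over



Up to 1.33 h both earlier runs make product at a nearly steady rate, so the readings there serve as rates. By then the west run has made 2.12 times the product of the north-west run, more than the 1.50 times as much enzyme charged. A straight line through the two rates reaches zero at 5.54 µM of enzyme, a reading with the scatter of its points, and the impurity charge is 5.6 µM, which comes from a different source.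

The reckoning here therefore takes the rate as proportional to E − Y, with E the enzyme and Y the impurity charged. At a fixed conversion the starting material stands alike, so its part cancels, and the order in enzyme is the charge-to-working ratio, f = E/(E − Y) = 1.39. Doubling E multiplies the rate by one plus f, 2.39.

An order of one asks f equal to one, hence no impurity, while zero rate sits at E equal to Y. The flask stands at 3.57 times that threshold, with 28.0% of its enzyme reckoned lost.

The forecast, holding that “the impurity apparently kills enzyme stoichiometrically”, gives 1.39 (1.28 to 1.52) and 2.39 (2.2 to 2.65), the same values as the reckoning here.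

The simulation gives an order of 1.4 and a factor of 2.39, both inside those ranges.

    starting material + enzyme → product + enzyme, rate k1*[starting material]^3*[enzyme]/(1 + ([starting material]/Kh1)^3) (0.0551 M, k = 10400 /M³/s)
    enzyme + impurity → spent catalyst (k = 730 /M/s)

At 0.300 h the flask holds impurity, the limiting reagent of the poisoning, at 0% of its charge, with enzyme at 72.0% and spent catalyst at 28.0% of the catalyst charged, and the same two catalyst shares stand at 30.0 h. With the poisoning step taken away, the flask has an order of 1.0, against 1.4 with that step, and with Y nil f is one. In the simulated run without that step, the rate at 50% conversion stands at 1.39 times the actual one, against f = 1.39.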